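## Retrosynthetic overview
1. Cut C1–C2 (CH2 on the quinone / vinyl carbon). This gives 2-(chloromethyl)-3-methyl-1,4-naphthoquinone, one step from menadione, and an E-vinylalane from a C35 terminal alkyne. Syn-methylalumination makes the E C2=C3 bond and installs the C3 methyl.
2. Cut C12–C13 (alkyl Grignard + allylic acetate, Cu catalysis). This gives a C2–C12 bromo-alkyne carrying C7 and C11, and a C13–C36 pentaenyl acetate carrying C31.
3. Cut C28–C29. This gives ω-brominated geranylgeranyl acetate and (R)-citronellyl bromide (chiral pool, C31).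
4. Cut C4–C5, then reconnect C5 to C12. This leads through TMS-propyne and (2S,6R)-2,6-dimethyloctane-1,8-diol back to an eight-membered silyl enol ether, cleaved by ozonolysis.
5. Key step: an enantioselective Cu-catalysed Me2Zn addition breaks the symmetry of cycloocta-2,7-dienone and sets C7. A second ligand-controlled addition sets C11. No ring is formed: the naphthoquinone is bought intact, and the eight-membered ring is a template that is only opened.

Chain numbering: C1 is the CH2 on the quinone and C36 is the chain end.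

Assumption: the phosphoramidite induces in the same sense as with cyclohex-2-enone, where the (S,R,R) ligand gives the (S)-3-alkyl ketone. If the eight-membered ring reverses this, the two ligand enantiomers are exchanged between steps 2 and 3.

## Route

Step 1
Reactants: 1 cyclooctanone
Product: 2 (2Z,7Z)-cycloocta-2,7-dien-1-one
Conditions: IBX (2-iodoxybenzoic acid, 4 equiv), DMSO/fluorobenzene 1:2, 80 °C
Reagents that add atoms: none
Why: Twofold IBX α,β-dehydrogenation of a ketone (Nicolaou-type desaturation through the enol) acts on both α-methylene pairs and is a one-step entry to this mirror-symmetric cross-conjugated dienone.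

Step 2 (key step)
Reactants: 2 (2Z,7Z)-cycloocta-2,7-dien-1-one
Product: 4 (2Z,7R)-7-methylcyclooct-2-en-1-one, via methylzinc dienolate 3 (not isolated)
Conditions: Me2Zn (1.5 equiv), Cu(OTf)2 (2.5 mol %), (R,S,S)-phosphoramidite L [(R)-binaphthol-derived, N,N-bis((S)-1-phenylethyl)] (5 mol %), toluene, −25 °C; 1 M HCl quench
Reagents that add atoms: dimethylzinc C[Zn]C
Why: In this copper–phosphoramidite enantioselective conjugate addition (Feringa-type ACA) the chiral catalyst selects one of the mirror-related enone faces, so the first methyl transfer breaks the symmetry and sets the future C7 as (R), and the cross-conjugated zinc dienolate formed is no longer an acceptor, so a second addition cannot occur.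

Step 3
Reactants: 4 (2Z,7R)-7-methylcyclooct-2-en-1-one
Product: 6 {[(1E,3S,7R)-3,7-dimethylcyclooct-1-en-1-yl]oxy}trimethylsilane, via methylzinc enolate 5 (not isolated)
Conditions: Me2Zn (1.5 equiv), Cu(OTf)2 (2.5 mol %), (S,R,R)-phosphoramidite L (5 mol %), toluene, −25 °C; then TMSOTf (1.5 equiv), −25 °C → rt; cold aq NaHCO3
Reagents that add atoms: dimethylzinc C[Zn]C; trimethylsilyl trifluoromethanesulfonate C[Si](C)(C)OS(=O)(=O)C(F)(F)F
Why: A second catalyst-controlled ACA with the mirror-image ligand overrides the remote methyl group and sets the future C11 (3S, cis to the first methyl), and O-silylation of the regiodefined zinc enolate preserves the broken symmetry, because the free ketone would be meso.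

Step 4
Reactants: 6 {[(1E,3S,7R)-3,7-dimethylcyclooct-1-en-1-yl]oxy}trimethylsilane
Product: 8 (2S,6R)-2,6-dimethyloctane-1,8-diol, via hydroxy acid 7 (not isolated)
Conditions: O3, CH2Cl2/MeOH 4:1, −78 °C; NaBH4, −78 °C → rt; acidify, extract, solvent swap; LiAlH4, THF, 0 °C → reflux
Reagents that add atoms: ozone [O-][O+]=O
Why: Ozonolysis of the electron-rich silyl enol ether cleaves only C1=C2, the α-methyl aldehyde is reduced in situ at low temperature before it can epimerise, and hydride reduction of the crude acid then gives the open-chain diol with both stereocentres intact.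

Step 5
Reactants: 8 (2S,6R)-2,6-dimethyloctane-1,8-diol
Product: 9 (2S,6R)-1,8-dibromo-2,6-dimethyloctane
Conditions: CBr4 (2.4 equiv), PPh3 (2.5 equiv), CH2Cl2, 0 °C → rt
Reagents that add atoms: tetrabromomethane BrC(Br)(Br)Br
Why: The double Appel bromination is a neutral SN2 process at two primary carbons and touches neither stereocentre.

Step 6
Reactants: 9 (2S,6R)-1,8-dibromo-2,6-dimethyloctane; 10 1-(trimethylsilyl)propyne
Product: 12 [(6R,10S)-11-bromo-6,10-dimethylundec-1-yn-1-yl]trimethylsilane, via 3-lithio-1-(trimethylsilyl)propyne 11 (not isolated)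
Conditions: 10 (1.0 equiv), n-BuLi (1.0 equiv), THF, −78 → −20 °C; then 9 (1.1 equiv), DMPU, −78 → −20 °C
Reagents that add atoms: none
Why: In this SN2 alkylation of a propargylic organolithium the unbranched CH2Br reacts roughly twenty times faster than the β-branched (isobutyl-type) CH2Br, so one equivalent of nucleophile forms only the C4–C5 bond.

Step 7
Reactants: 13 (2E,6E,10E)-geranylgeraniol
Product: 14 (2E,6E,10E)-geranylgeranyl acetate
Conditions: Ac2O, pyridine, DMAP (cat.), CH2Cl2, 0 °C → rt
Reagents that add atoms: acetic anhydride CC(=O)OC(C)=O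
Why: The DMAP-catalysed acetylation installs a group that protects the alcohol in steps 8–10, deactivates the nearest alkene in step 8 and serves as the leaving group in step 11.

Step 8
Reactants: 14 (2E,6E,10E)-geranylgeranyl acetate
Product: 15 (2E,6E,10E,14E)-16-hydroxy-3,7,11,15-tetramethylhexadeca-2,6,10,14-tetraen-1-yl acetate
Conditions: SeO2 (0.1 equiv), t-BuOOH (2 equiv, decane), salicylic acid (0.1 equiv), CH2Cl2, 0 °C → rt, stopped at ca. 60 % conversion, 14 recycled
Reagents that add atoms: selenium dioxide O=[Se]=O (catalytic oxygen carrier); tert-butyl hydroperoxide CC(C)(C)OO (terminal oxygen source)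
Why: The Sharpless-type catalytic SeO2 allylic oxidation (ene reaction, then [2,3]-shift) prefers the terminal isopropylidene group and gives the E-allylic alcohol, which fixes the E geometry of the future C26=C27 bond.

Step 9
Reactants: 15 (2E,6E,10E,14E)-16-hydroxy-3,7,11,15-tetramethylhexadeca-2,6,10,14-tetraen-1-yl acetate
Product: 16 (2E,6E,10E,14E)-16-bromo-3,7,11,15-tetramethylhexadeca-2,6,10,14-tetraen-1-yl acetate
Conditions: CBr4, PPh3, CH2Cl2, −20 → 0 °C, used at once
Reagents that add atoms: tetrabromomethane BrC(Br)(Br)Br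
Why: Appel bromination of a primary allylic alcohol under neutral conditions proceeds without allylic transposition or E/Z loss and leaves the acetate untouched.

Step 10
Reactants: 16 (2E,6E,10E,14E)-16-bromo-3,7,11,15-tetramethylhexadeca-2,6,10,14-tetraen-1-yl acetate; 17 (R)-citronellyl bromide
Product: 19 (2E,6E,10E,14E,19S)-3,7,11,15,19,23-hexamethyltetracosa-2,6,10,14,22-pentaen-1-yl acetate, via citronellylmagnesium bromide 18 (not isolated)
Conditions: 17, Mg, THF, 45 °C; slow addition (1.05 equiv) to 16, Li2CuCl4 (3 mol %), THF, −78 → −40 °C; aq NH4Cl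
Reagents that add atoms: none
Why: In this copper-catalysed Grignard allylic substitution (Kochi/Fouquet–Schlosser type) the allylic bromide reacts far faster than the allylic acetate at low temperature, Li2CuCl4 in THF with slow addition favours attack at the primary α carbon with retention of E geometry, and C31 comes unchanged from the chiral pool.

Step 11
Reactants: 12 [(6R,10S)-11-bromo-6,10-dimethylundec-1-yn-1-yl]trimethylsilane; 19 (2E,6E,10E,14E,19S)-3,7,11,15,19,23-hexamethyltetracosa-2,6,10,14,22-pentaen-1-yl acetate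
Product: 21 trimethyl[(6R,10S,13E,17E,21E,25E,30S)-6,10,14,18,22,26,30,34-octamethylpentatriaconta-13,17,21,25,33-pentaen-1-yn-1-yl]silane, via alkylmagnesium bromide 20 (not isolated)
Conditions: 12 (1.3 equiv), Mg, THF, 50 °C; then 19, Li2CuCl4 (5 mol %), THF, −20 → 0 °C; aq NH4Cl
Reagents that add atoms: none
Why: Copper-catalysed Grignard substitution of a geranyl-type acetate is α-selective because the γ carbon is fully substituted, it keeps the E alkene, and the silylated alkyne and both stereocentres are inert to Mg and Cu.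

Step 12
Reactants: 21 trimethyl[(6R,10S,13E,17E,21E,25E,30S)-6,10,14,18,22,26,30,34-octamethylpentatriaconta-13,17,21,25,33-pentaen-1-yn-1-yl]silane
Product: 22 (6R,10S,13E,17E,21E,25E,30S)-6,10,14,18,22,26,30,34-octamethylpentatriaconta-13,17,21,25,33-pentaen-1-yne
Conditions: K2CO3 (0.2 equiv), MeOH/THF 1:1, rt
Reagents that add atoms: none
Why: Base-catalysed methanolytic protodesilylation of an alkynylsilane is selective for the C(sp)–Si bond and affects nothing else in this hydrocarbon.

Step 13
Reactants: 23 menadione (2-methylnaphthalene-1,4-dione)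
Product: 24 2-(chloromethyl)-3-methylnaphthalene-1,4-dione
Conditions: 37 % aq CH2O, HCl (g), AcOH, rt, dark
Reagents that add atoms: formaldehyde C=O; hydrogen chloride Cl
Why: The acid-mediated (Blanc-type) chloromethylation can only occur at the single free quinone position C3 and gives the benzylic-type chloride without changing the quinone oxidation level.

Step 14
Reactants: 22 (6R,10S,13E,17E,21E,25E,30S)-6,10,14,18,22,26,30,34-octamethylpentatriaconta-13,17,21,25,33-pentaen-1-yne; 24 2-(chloromethyl)-3-methylnaphthalene-1,4-dione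
Product: 26 2-methyl-3-[(2E,7R,11S,14E,18E,22E,26E,31S)-3,7,11,15,19,23,27,31,35-nonamethylhexatriaconta-2,14,18,22,26,34-hexaen-1-yl]naphthalene-1,4-dione, via vinylalane 25 (not isolated)
Conditions: Me3Al (2 equiv), Cp2ZrCl2 (0.25 equiv), ClCH2CH2Cl, 0 °C → rt; volatiles removed, hexane, Zr salts filtered off; then 24 (1.1 equiv), NiCl2(PPh3)2 (5 mol %)/n-BuLi (10 mol %) (zerovalent nickel made in situ), THF, −20 °C → rt; dil. HCl
Reagents that add atoms: trimethylaluminium C[Al](C)C
Why: Negishi zirconium-catalysed syn-methylalumination is selective for the terminal alkyne over trisubstituted alkenes and fixes the E C2=C3 geometry, and the stereoretentive nickel-catalysed sp2–sp3 cross-coupling with the chloromethylquinone forms C1–C2 directly at the quinone oxidation level, so no protection or final oxidation is needed.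

## Compound list
1 | cyclooctanone | O=C1CCCCCCC1 | starting material
2 | (2Z,7Z)-cycloocta-2,7-dien-1-one | O=C1/C=C\CCC/C=C\1 | intermediate
3 | methylzinc (3R)-3-methylcycloocta-1,7-dien-1-olate | C[Zn]O/C1=C/[C@H](C)CCC/C=C\1 | intermediate
4 | (2Z,7R)-7-methylcyclooct-2-en-1-one | O=C1/C=C\CCC[C@@H](C)C1 | intermediate
5 | methylzinc (3S,7R)-3,7-dimethylcyclooct-1-en-1-olate | C[Zn]O/C1=C/[C@@H](C)CCC[C@@H](C)C1 | intermediate
6 | {[(1E,3S,7R)-3,7-dimethylcyclooct-1-en-1-yl]oxy}trimethylsilane | C[Si](C)(C)O/C1=C/[C@@H](C)CCC[C@@H](C)C1 | intermediate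
7 | (3R,7S)-8-hydroxy-3,7-dimethyloctanoic acid | OC[C@@H](C)CCC[C@@H](C)CC(=O)O | intermediate
8 | (2S,6R)-2,6-dimethyloctane-1,8-diol | OC[C@@H](C)CCC[C@@H](C)CCO | intermediate
9 | (2S,6R)-1,8-dibromo-2,6-dimethyloctane | BrC[C@@H](C)CCC[C@@H](C)CCBr | intermediate
10 | 1-(trimethylsilyl)propyne | CC#C[Si](C)(C)C | starting material
11 | 3-lithio-1-(trimethylsilyl)propyne | [Li]CC#C[Si](C)(C)C | intermediate
12 | [(6R,10S)-11-bromo-6,10-dimethylundec-1-yn-1-yl]trimethylsilane | BrC[C@@H](C)CCC[C@@H](C)CCCC#C[Si](C)(C)C | intermediate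
13 | (2E,6E,10E)-geranylgeraniol | CC(C)=CCC/C(C)=C/CC/C(C)=C/CC/C(C)=C/CO | starting material
14 | (2E,6E,10E)-geranylgeranyl acetate | CC(C)=CCC/C(C)=C/CC/C(C)=C/CC/C(C)=C/COC(C)=O | intermediate
15 | (2E,6E,10E,14E)-16-hydroxy-3,7,11,15-tetramethylhexadeca-2,6,10,14-tetraen-1-yl acetate | OC/C(C)=C/CC/C(C)=C/CC/C(C)=C/CC/C(C)=C/COC(C)=O | intermediate
16 | (2E,6E,10E,14E)-16-bromo-3,7,11,15-tetramethylhexadeca-2,6,10,14-tetraen-1-yl acetate | BrC/C(C)=C/CC/C(C)=C/CC/C(C)=C/CC/C(C)=C/COC(C)=O | intermediate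
17 | (R)-citronellyl bromide, (6R)-8-bromo-2,6-dimethyloct-2-ene | CC(C)=CCC[C@@H](C)CCBr | starting material
18 | [(3R)-3,7-dimethyloct-6-en-1-yl]magnesium bromide | CC(C)=CCC[C@@H](C)CC[Mg]Br | intermediate
19 | (2E,6E,10E,14E,19S)-3,7,11,15,19,23-hexamethyltetracosa-2,6,10,14,22-pentaen-1-yl acetate | CC(C)=CCC[C@@H](C)CCC/C(C)=C/CC/C(C)=C/CC/C(C)=C/CC/C(C)=C/COC(C)=O | intermediate
20 | [(2S,6R)-2,6-dimethyl-11-(trimethylsilyl)undec-10-yn-1-yl]magnesium bromide | Br[Mg]C[C@@H](C)CCC[C@@H](C)CCCC#C[Si](C)(C)C | intermediate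
21 | trimethyl[(6R,10S,13E,17E,21E,25E,30S)-6,10,14,18,22,26,30,34-octamethylpentatriaconta-13,17,21,25,33-pentaen-1-yn-1-yl]silane | CC(C)=CCC[C@@H](C)CCC/C(C)=C/CC/C(C)=C/CC/C(C)=C/CC/C(C)=C/CC[C@@H](C)CCC[C@@H](C)CCCC#C[Si](C)(C)C | intermediate
22 | (6R,10S,13E,17E,21E,25E,30S)-6,10,14,18,22,26,30,34-octamethylpentatriaconta-13,17,21,25,33-pentaen-1-yne | CC(C)=CCC[C@@H](C)CCC/C(C)=C/CC/C(C)=C/CC/C(C)=C/CC/C(C)=C/CC[C@@H](C)CCC[C@@H](C)CCCC#C | intermediate
23 | menadione (2-methylnaphthalene-1,4-dione) | CC1=CC(=O)c2ccccc2C1=O | starting material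
24 | 2-(chloromethyl)-3-methylnaphthalene-1,4-dione | CC1=C(CCl)C(=O)c2ccccc2C1=O | intermediate
25 | dimethyl[(1E,6R,10S,13E,17E,21E,25E,30S)-2,6,10,14,18,22,26,30,34-nonamethylpentatriaconta-1,13,17,21,25,33-hexaen-1-yl]alumane | CC(C)=CCC[C@@H](C)CCC/C(C)=C/CC/C(C)=C/CC/C(C)=C/CC/C(C)=C/CC[C@@H](C)CCC[C@@H](C)CCC/C(C)=C/[Al](C)C | intermediate
26 | 2-methyl-3-[(2E,7R,11S,14E,18E,22E,26E,31S)-3,7,11,15,19,23,27,31,35-nonamethylhexatriaconta-2,14,18,22,26,34-hexaen-1-yl]naphthalene-1,4-dione | CC(C)=CCC[C@@H](C)CCC/C(C)=C/CC/C(C)=C/CC/C(C)=C/CC/C(C)=C/CC[C@@H](C)CCC[C@@H](C)CCC/C(C)=C/CC1=C(C)C(=O)c2ccccc2C1=O | target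

## Step count
- Total steps: 14.
- Longest linear sequence: 9 steps (1, 2, 3, 4, 5, 6, 11, 12, 14).

## Steps most likely to fail, with fallbacks

**Step 6** may fail because it relies only on a steric rate difference between two primary bromides. The fallback tells the two chain ends apart by oxidation level instead. It sets out from hydroxy acid 7, which is now isolated. MeOH with catalytic TMSCl gives methyl (3R,7S)-8-hydroxy-3,7-dimethyloctanoate F1. CBr4/PPh3 then gives methyl (3R,7S)-8-bromo-3,7-dimethyloctanoate F2. Reduction with i-Bu2AlH (CH2Cl2, −78 → 0 °C) gives (3R,7S)-8-bromo-3,7-dimethyloctan-1-ol F3. I2/PPh3/imidazole gives (2S,6R)-1-bromo-8-iodo-2,6-dimethyloctane F4. Organolithium 11 at −78 °C displaces only the unbranched iodide, and the fallback comes back to the route at 12.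

**Step 10** may fail because 16 has two allylic electrophilic sites and the tail-type bromide could react with allylic transposition. The fallback replaces the organocopper substitution by a sulfone-stabilised carbanion, which attacks allylic bromides only at the α carbon. It sets out from 17 and 16. PhSO2Na in DMF converts 17 into {[(3R)-3,7-dimethyloct-6-en-1-yl]sulfonyl}benzene F5. n-BuLi (THF, −78 °C) gives the α-lithio sulfone F6. Alkylation with 16 at −78 °C gives (2E,6E,10E,14E,19R)-17-(benzenesulfonyl)-3,7,11,15,19,23-hexamethyltetracosa-2,6,10,14,22-pentaen-1-yl acetate F7 as both C17 epimers. Mg in MeOH (HgCl2 cat.) removes the sulfonyl group and transesterifies the acetate, giving (2E,6E,10E,14E,19S)-3,7,11,15,19,23-hexamethyltetracosa-2,6,10,14,22-pentaen-1-ol F8. Ac2O/pyridine then comes back to the route at 19.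

**Step 14** may fail because a free quinone meets an organoalane and zerovalent nickel on the most precious material. The fallback masks the quinone as an arene during C–C bond formation and unveils it by oxidative dearomatisation. It sets out from alkyne 22, carboaluminated to 25 as before. Commercial 1,4-dimethoxy-2-methylnaphthalene F9 is chloromethylated ((CH2O)n, HCl, AcOH) to 2-(chloromethyl)-1,4-dimethoxy-3-methylnaphthalene F10. Coupling of F10 with 25 under the same NiCl2(PPh3)2/n-BuLi catalysis gives 1,4-dimethoxy-2-methyl-3-[(2E,7R,11S,14E,18E,22E,26E,31S)-3,7,11,15,19,23,27,31,35-nonamethylhexatriaconta-2,14,18,22,26,34-hexaen-1-yl]naphthalene F11. Oxidation with (NH4)2Ce(NO3)6 in MeCN/CH2Cl2/H2O at 0 °C then comes back to the route at 26.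

## Further compounds
F1 | step 6 | methyl (3R,7S)-8-hydroxy-3,7-dimethyloctanoate | OC[C@@H](C)CCC[C@@H](C)CC(=O)OC
F2 | step 6 | methyl (3R,7S)-8-bromo-3,7-dimethyloctanoate | BrC[C@@H](C)CCC[C@@H](C)CC(=O)OC
F3 | step 6 | (3R,7S)-8-bromo-3,7-dimethyloctan-1-ol | BrC[C@@H](C)CCC[C@@H](C)CCO
F4 | step 6 | (2S,6R)-1-bromo-8-iodo-2,6-dimethyloctane | BrC[C@@H](C)CCC[C@@H](C)CCI
F5 | step 10 | {[(3R)-3,7-dimethyloct-6-en-1-yl]sulfonyl}benzene | CC(C)=CCC[C@@H](C)CCS(=O)(=O)c1ccccc1
F6 | step 10 | α-lithio derivative of F5, {[(3R)-1-lithio-3,7-dimethyloct-6-en-1-yl]sulfonyl}benzene | CC(C)=CCC[C@@H](C)CC([Li])S(=O)(=O)c1ccccc1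
F7 | step 10 | (2E,6E,10E,14E,19R)-17-(benzenesulfonyl)-3,7,11,15,19,23-hexamethyltetracosa-2,6,10,14,22-pentaen-1-yl acetate (both C17 epimers) | CC(C)=CCC[C@@H](C)CC(C/C(C)=C/CC/C(C)=C/CC/C(C)=C/CC/C(C)=C/COC(C)=O)S(=O)(=O)c1ccccc1
F8 | step 10 | (2E,6E,10E,14E,19S)-3,7,11,15,19,23-hexamethyltetracosa-2,6,10,14,22-pentaen-1-ol | CC(C)=CCC[C@@H](C)CCC/C(C)=C/CC/C(C)=C/CC/C(C)=C/CC/C(C)=C/CO
F9 | step 14 | 1,4-dimethoxy-2-methylnaphthalene | COc1cc(C)c(OC)c2ccccc12
F10 | step 14 | 2-(chloromethyl)-1,4-dimethoxy-3-methylnaphthalene | COc1c(C)c(CCl)c(OC)c2ccccc12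
F11 | step 14 | 1,4-dimethoxy-2-methyl-3-[(2E,7R,11S,14E,18E,22E,26E,31S)-3,7,11,15,19,23,27,31,35-nonamethylhexatriaconta-2,14,18,22,26,34-hexaen-1-yl]naphthalene | CC(C)=CCC[C@@H](C)CCC/C(C)=C/CC/C(C)=C/CC/C(C)=C/CC/C(C)=C/CC[C@@H](C)CCC[C@@H](C)CCC/C(C)=C/Cc1c(C)c(OC)c2ccccc2c1OC
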